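All runs stem from a simulated flask with constants of no real substance; scatter was added.

- The north run and the east run differ in charge by a factor of 4.17, and this flask's 0.25 M lies between them.

| flask | substrate | remark | time |
|---|---|---|---|
| north | 0.12 M | run made earlier |  |
| east | 0.50 M | run made earlier |  |
| flask | 0.25 M |  | 4.0 min |

| run | time / min | target / % |
|---|---|---|
| north | 0.417 | 31.0 |
| north | 0.667 | 43.4 |
| north | 1.00 | 53.6 |
| north | 2.00 | 57.0 |
| north | 3.00 | 48.6 |
| east | 0.417 | 30.9 |
| east | 0.667 | 43.2 |
| east | 1.00 | 53.2 |
| east | 2.00 | 57.4 |
| east | 3.00 | 48.8 |

(readings scatter by 0.3 percentage points)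

1. time up to 4.0 min at which target stands highest
2. the amount of target, in percent of the substrate charged, at that time

- I set two amounts against each other. The first is the east-minus-north gap at 2.00 min, the reading nearest the top, which is 0.4 percentage points; the second is the scatter of a difference of two readings, 0.42 points.
- Their ratio is 0.943. This charge shift has as its zero a percentage curve that takes no notice of the charge.
- The gap is smaller than the scatter, and at 1.00 min it has the other sign, −0.4 points, so I read the runs as first-order behaviour and carry their curve to this flask.
- I therefore expect this flask to hold about 57.2 % at 2.00 min, with its top between 1.00 min and 3.00 min.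
- The forecast gives 1.65 min (1.45 min to 1.85 min) and 58 % (57.3 % to 59 %), holding that “the flask should follow the same curve”.
- This flask peaks at 1.63 min with 58.5 %, and holds 57.3 % at 2.00 min.

    substrate ⇌ intermediate A (K = 0.410, k = 0.160 s⁻¹)
    substrate ⇌ intermediate B (K = 1.40, k = 0.0750 s⁻¹)
    intermediate B → target (k = 0.100 s⁻¹)
    target ⇌ isomer of the product (K = 5.30, k = 0.00600 s⁻¹)
    substrate ⇌ dormant form (K = 0.940, k = 0.110 s⁻¹)

- The neighbour with 0.42 M also lies between the charges of the two runs, so I expect its charge shift against this flask to stay below 0.943. It does: its best is 58.5 % against 58.5 %. At 4.00 min that neighbour holds 39.3 % target and 59.3 % isomer of the product.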